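## Retrosynthetic overview

1. The oxane is the only ring and is closed last but one: its O–CH bond and the bond from that CH to the acrylate α-carbon come from an acyclic 2-substituted pent-4-en-1-ol plus methyl 2-bromoacrylate (palladium 1,1-oxyalkenylation), then ester and acetonide removal.
2. The pentenol comes from a trans-4,5-disubstituted γ-butyrolactone (lactol, methylenation, glycol cleavage of the spare carbon).
3. Key union: the bond between the ring CH that carries the side chain and the first side-chain CH2 is made by a light-driven Giese addition of a primary alkyl radical to (S)-5-(hydroxymethyl)furan-2(5H)-one, anti to its CH2OH.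
4. The radical precursor (an iodide carrying the protected diol) comes from (R)-3-hydroxyoxolan-2-one: methyl ketone, then chelation-controlled addition of homogeranylmagnesium iodide to set the tertiary carbinol.
5. Homogeranyl iodide comes from geranyl bromide by one-carbon homologation. Ring order: temporary dioxolane, then the butyrolactone carried over from the butenolide (later opened), then the oxane.

Notation: C-1 to C-24 number the target carbons in the order of its SMILES string (C-1 CH2=, C-2, C-3 CO2H; C-4 to C-7 and C-24 in the oxane; C-8 to C-23 in the side chain; C-12 is the methyl on C-11). hGer = homogeranyl = (3E)-4,8-dimethylnona-3,7-dien-1-yl. Diox = (4R,5R)-5-hGer-2,2,5-trimethyl-1,3-dioxolan-4-yl (the C-10/C-11 acetonide).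

Assumption: 1, 4, 11 and 17 are bought (4 is the catalogue lactone derived from D-malic acid, 11 the cellulose-derived butenolide); selectivities quoted are estimates.

## Route

Step 1
Reactants: 1 geranyl bromide, (2E)-1-bromo-3,7-dimethylocta-2,6-diene
Product: 2 homogeranyl phenyl sulfide, {[(3E)-4,8-dimethylnona-3,7-dien-1-yl]sulfanyl}benzene
Conditions: PhSCH3, n-BuLi, DABCO, THF, 0 °C; then 1, −78 °C → rt
Reagents that add atoms: thioanisole, CSc1ccccc1
Why: SN2 alkylation of (phenylthio)methyllithium by the allylic bromide (first half of the Corey–Jautelat one-carbon homologation) adds the future C-13 without touching the E olefin.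

Step 2
Reactants: 2 homogeranyl phenyl sulfide
Product: 3 homogeranyl iodide, (3E)-1-iodo-4,8-dimethylnona-3,7-diene
Conditions: MeI, NaI, DMF, 75 °C
Reagents that add atoms: iodomethane, CI
Why: S-methylation to the sulfonium salt and displacement by iodide (second half of the Corey–Jautelat homologation) gives the primary iodide with both trisubstituted olefins unchanged.

Step 3
Reactants: 4 (3R)-3-hydroxyoxolan-2-one
Product: 6 (3R)-3,5-dihydroxypentan-2-one (handled as its cyclic hemiketal), via dilithium lactolate 5 (not isolated)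
Conditions: MeLi (2.05 equiv), THF, −78 °C; AcOH, −78 °C
Reagents that add atoms: methyllithium, [Li]C
Why: Nucleophilic addition of one organolithium to the lactone stops at the alkoxide-stabilised lactolate at −78 °C, so a cold quench gives the methyl ketone with the bought C-10 centre untouched.

Step 4
Reactants: 3 homogeranyl iodide; 6 (3R)-3,5-dihydroxypentan-2-one
Product: 8 (3R,4R,7E)-4,8,12-trimethyltrideca-7,11-diene-1,3,4-triol, via homogeranylmagnesium iodide 7 (not isolated)
Conditions: 3, Mg, THF, rt (gives 7); 6, t-BuMgCl (2.0 equiv), THF, −78 °C, then 7 (1.5 equiv), −78 → 0 °C; aq. NH4Cl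
Reagents that add atoms: none
Why: Cram-chelate Grignard addition, in which the five-membered magnesium alkoxide–ketone chelate is attacked from the face of the C-10 hydrogen, sets the tertiary carbinol C-11 as R under control of the bought C-10 centre (est. ≥10:1).

Step 5
Reactants: 8 (3R,4R,7E)-4,8,12-trimethyltrideca-7,11-diene-1,3,4-triol
Product: 9 2-(Diox)ethan-1-ol
Conditions: Me2C(OMe)2, PPTS (cat.), acetone, rt
Reagents that add atoms: 2,2-dimethoxypropane, COC(C)(C)OC
Why: Acid-catalysed transketalisation gives the five-membered acetonide of the secondary/tertiary 1,2-diol, which is preferred over the six-membered 1,3-dioxane, and leaves the primary alcohol free.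

Step 6
Reactants: 9 2-(Diox)ethan-1-ol
Product: 10 (4R,5R)-5-hGer-4-(2-iodoethyl)-2,2,5-trimethyl-1,3-dioxolane
Conditions: I2, PPh3, imidazole, CH2Cl2, 0 °C
Reagents that add atoms: iodine, II
Why: Appel-type iodination (Garegg–Samuelsson conditions) converts the only free, primary alcohol under imidazole-buffered conditions that the acetonide tolerates.

Step 7
Reactants: 10 (4R,5R)-5-hGer-4-(2-iodoethyl)-2,2,5-trimethyl-1,3-dioxolane; 11 (5S)-5-(hydroxymethyl)furan-2(5H)-one
Product: 12 (4S,5S)-4-[2-(Diox)ethyl]-5-(hydroxymethyl)oxolan-2-one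
Conditions: 11 (2.5 equiv), Mn2(CO)10 (10 mol%), Hantzsch ester (1.5 equiv), 2,6-lutidine (1.5 equiv), MeCN, blue LEDs (450 nm), rt
Reagents that add atoms: none
Why: Light-driven Giese reaction under base-free conditions that do not racemise the butenolide: photolysed Mn2(CO)10 abstracts iodine from 10, the primary radical adds to the butenolide β-carbon anti to the CH2OH group (trans, est. ≥10:1) and Hantzsch ester delivers hydrogen, which forms the C-7–C-8 bond and sets C-7 under control of the bought butenolide centre.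

Step 8
Reactants: 12 (4S,5S)-4-[2-(Diox)ethyl]-5-(hydroxymethyl)oxolan-2-one
Product: 13 (4S,5S)-4-[2-(Diox)ethyl]-5-(hydroxymethyl)oxolan-2-ol (both anomers)
Conditions: i-Bu2AlH (2.5 equiv), CH2Cl2, −78 °C; aq. KNaC4H4O6
Reagents that add atoms: none
Why: Partial reduction of the γ-lactone to the lactol, whose aluminium hemiacetal does not collapse at −78 °C, leaves the acetonide and all stereocentres untouched.

Step 9
Reactants: 13 (4S,5S)-4-[2-(Diox)ethyl]-5-(hydroxymethyl)oxolan-2-ol
Product: 14 (2S,3S)-3-[2-(Diox)ethyl]hex-5-ene-1,2-diol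
Conditions: Ph3PCH3Br, KOt-Bu, THF, 0 °C → rt
Reagents that add atoms: methyltriphenylphosphonium bromide, C[P+](c1ccccc1)(c1ccccc1)c1ccccc1.[Br-]
Why: Wittig methylenation of the open hydroxy-aldehyde form of the lactol installs the terminal olefin (C-5=C-4), and no stereocentre is α to the aldehyde.

Step 10
Reactants: 14 (2S,3S)-3-[2-(Diox)ethyl]hex-5-ene-1,2-diol
Product: 16 (2S)-2-[2-(Diox)ethyl]pent-4-en-1-ol, via (2S)-2-[2-(Diox)ethyl]pent-4-enal 15 (not isolated)
Conditions: NaIO4, THF–pH 7 buffer, 0 °C; then NaBH4, MeOH, 0 °C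
Reagents that add atoms: none
Why: Malaprade glycol cleavage removes the spare butenolide carbon, and immediate borohydride reduction of the α-branched aldehyde at 0 °C and neutral pH gives the C-24 alcohol without epimerising C-7.

Step 11
Reactants: 16 (2S)-2-[2-(Diox)ethyl]pent-4-en-1-ol; 17 methyl 2-bromoprop-2-enoate
Product: 19 methyl 2-{(2R,5R)-5-[2-(Diox)ethyl]oxan-2-yl}prop-2-enoate, via dienoate 18 (not isolated)
Conditions: 17 (1.5 equiv, slow addition), Pd(OAc)2 (5 mol%), n-Bu4NCl (1 equiv), K2CO3 (2.5 equiv), DMF, 70 °C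
Reagents that add atoms: none
Why: Proposed new method: the divalent vinylpalladium formed from 17 and zerovalent palladium inserts the terminal olefin of 16 (new bond to C-4), β-hydride elimination and re-addition (through 18·HPdBr) move palladium to a 2-(methoxycarbonyl)allyl complex over C-4/C-2/C-1, and the tethered C-24 hydroxyl attacks C-4 through a chair-like six-membered transition state with the C-7 substituent equatorial, which closes the oxane and sets C-4 trans to C-7; the closest known reactions are Larock-type palladium-migration heteroannulations of vinylic halides with olefinic sulfonamides or carboxylic acids and Sigman-type 1,1-difunctionalisations of terminal olefins, neither shown with an aliphatic alcohol nucleophile or an α-haloacrylate.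

Step 12
Reactants: 19 methyl 2-{(2R,5R)-5-[2-(Diox)ethyl]oxan-2-yl}prop-2-enoate
Product: 21 2-{(2R,5S)-5-[(3R,4R,7E)-3,4-dihydroxy-4,8,12-trimethyltrideca-7,11-dien-1-yl]oxan-2-yl}prop-2-enoic acid (CNP0285744.2), via lithium carboxylate 20 (not isolated)
Conditions: LiOH, THF–H2O, rt; then 1 M HCl (pH 1), rt
Reagents that add atoms: lithium hydroxide, [Li+].[OH-]
Why: Ester saponification followed by acidification, which also hydrolyses the acetonide (acid-catalysed ketal hydrolysis), frees the acid and the diol without touching a stereocentre.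

## Compound list

1 | geranyl bromide, (2E)-1-bromo-3,7-dimethylocta-2,6-diene | BrC/C=C(\C)CCC=C(C)C | starting material
2 | homogeranyl phenyl sulfide, {[(3E)-4,8-dimethylnona-3,7-dien-1-yl]sulfanyl}benzene | c1ccccc1SCC/C=C(\C)CCC=C(C)C | intermediate
3 | homogeranyl iodide, (3E)-1-iodo-4,8-dimethylnona-3,7-diene | ICC/C=C(\C)CCC=C(C)C | intermediate
4 | (3R)-3-hydroxyoxolan-2-one [(R)-α-hydroxy-γ-butyrolactone] | O[C@@H]1CCOC1=O | starting material
5 | dilithium (3R)-2-methyloxolane-2,3-diolate (not isolated) | [Li+].[Li+].CC1([O-])OCC[C@H]1[O-] | intermediate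
6 | (3R)-3,5-dihydroxypentan-2-one (in equilibrium with its cyclic hemiketal) | CC(=O)[C@H](O)CCO | intermediate
7 | homogeranylmagnesium iodide (not isolated) | I[Mg]CC/C=C(\C)CCC=C(C)C | intermediate
8 | (3R,4R,7E)-4,8,12-trimethyltrideca-7,11-diene-1,3,4-triol | OCC[C@@H](O)[C@](C)(O)CC/C=C(\C)CCC=C(C)C | intermediate
9 | 2-[(4R,5R)-5-hGer-2,2,5-trimethyl-1,3-dioxolan-4-yl]ethan-1-ol | OCC[C@H]1OC(C)(C)O[C@]1(C)CC/C=C(\C)CCC=C(C)C | intermediate
10 | (4R,5R)-5-hGer-4-(2-iodoethyl)-2,2,5-trimethyl-1,3-dioxolane | ICC[C@H]1OC(C)(C)O[C@]1(C)CC/C=C(\C)CCC=C(C)C | intermediate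
11 | (5S)-5-(hydroxymethyl)furan-2(5H)-one | O=C1C=C[C@@H](CO)O1 | starting material
12 | (4S,5S)-4-[2-(Diox)ethyl]-5-(hydroxymethyl)oxolan-2-one (4,5-trans) | O=C1C[C@H](CC[C@H]2OC(C)(C)O[C@]2(C)CC/C=C(\C)CCC=C(C)C)[C@@H](CO)O1 | intermediate
13 | (4S,5S)-4-[2-(Diox)ethyl]-5-(hydroxymethyl)oxolan-2-ol (both anomers) | OC1C[C@H](CC[C@H]2OC(C)(C)O[C@]2(C)CC/C=C(\C)CCC=C(C)C)[C@@H](CO)O1 | intermediate
14 | (2S,3S)-3-[2-(Diox)ethyl]hex-5-ene-1,2-diol | C=CC[C@H](CC[C@H]1OC(C)(C)O[C@]1(C)CC/C=C(\C)CCC=C(C)C)[C@H](O)CO | intermediate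
15 | (2S)-2-[2-(Diox)ethyl]pent-4-enal (not isolated) | C=CC[C@@H](C=O)CC[C@H]1OC(C)(C)O[C@]1(C)CC/C=C(\C)CCC=C(C)C | intermediate
16 | (2S)-2-[2-(Diox)ethyl]pent-4-en-1-ol | C=CC[C@@H](CO)CC[C@H]1OC(C)(C)O[C@]1(C)CC/C=C(\C)CCC=C(C)C | intermediate
17 | methyl 2-bromoprop-2-enoate | C=C(Br)C(=O)OC | starting material
18 | methyl (3E,6S)-8-(Diox)-6-(hydroxymethyl)-2-methylideneoct-3-enoate (not isolated) | C=C(C(=O)OC)/C=C/C[C@@H](CO)CC[C@H]1OC(C)(C)O[C@]1(C)CC/C=C(\C)CCC=C(C)C | intermediate
19 | methyl 2-{(2R,5R)-5-[2-(Diox)ethyl]oxan-2-yl}prop-2-enoate (2,5-trans; ring C-5 reads R by CIP while the acetonide is on, same spatial arrangement as 5S in 21) | C=C(C(=O)OC)[C@H]1CC[C@H](CC[C@H]2OC(C)(C)O[C@]2(C)CC/C=C(\C)CCC=C(C)C)CO1 | intermediate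
20 | lithium 2-{(2R,5R)-5-[2-(Diox)ethyl]oxan-2-yl}prop-2-enoate (not isolated) | [Li+].C=C(C(=O)[O-])[C@H]1CC[C@H](CC[C@H]2OC(C)(C)O[C@]2(C)CC/C=C(\C)CCC=C(C)C)CO1 | intermediate
21 | 2-{(2R,5S)-5-[(3R,4R,7E)-3,4-dihydroxy-4,8,12-trimethyltrideca-7,11-dien-1-yl]oxan-2-yl}prop-2-enoic acid | C=C(C(=O)O)[C@H]1CC[C@H](CC[C@@H](O)[C@](C)(O)CC/C=C(\C)CCC=C(C)C)CO1 | target

## Step count and risk

Total step count: 12.
Longest linear sequence: 11 steps (1 → 2 → 3 → 8 → 9 → 10 → 12 → 13 → 14 → 16 → 19 → 21). The branch from 4 is 10 steps.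

Three steps most likely to fail:

Step 4 (chelation-controlled addition to the free α-hydroxy ketone). The magnesium lactolate may open slowly, the ketone may enolise, and the diastereomer ratio at C-11 may be lower than hoped. The fallback uses a neutral ether oxygen for the chelate in place of the free alkoxide; it sets out from 4 and comes back at 8. Lactone 4 is etherified with 4-methoxybenzyl trichloroacetimidate (cat. CSA, CH2Cl2) to (3R)-3-[(4-methoxyphenyl)methoxy]oxolan-2-one F1. MeLi (1.05 equiv, THF, −78 °C) gives (3R)-5-hydroxy-3-[(4-methoxyphenyl)methoxy]pentan-2-one F2. After deprotonation of its hydroxyl with t-BuMgCl, addition of 7 in the presence of MgBr2·OEt2 (Cram chelate through the ether oxygen) gives (3R,4R,7E)-3-[(4-methoxyphenyl)methoxy]-4,8,12-trimethyltrideca-7,11-diene-1,4-diol F3. DDQ in wet CH2Cl2 removes the ether and returns 8.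

Step 7 (light-driven Giese union). Risks are premature reduction of the radical, a lower anti selectivity with the unprotected hydroxymethyl group, and loss of the acetonide if the acid formed is not buffered. The fallback is a polar conjugate addition in place of the radical addition; it sets out from 10 and 11 and comes back at 12. Butenolide 11 is silylated (t-BuPh2SiCl, imidazole, DMF) to (5S)-5-({[tert-butyl(diphenyl)silyl]oxy}methyl)furan-2(5H)-one F4. Iodide 10 and Mg (THF) give [2-(Diox)ethyl]magnesium iodide F5. F5 adds to F4 under CuBr·SMe2 catalysis with Me3SiCl (THF, −78 °C), anti to the silyloxymethyl group, to give (4S,5S)-5-({[tert-butyl(diphenyl)silyl]oxy}methyl)-4-[2-(Diox)ethyl]oxolan-2-one F6. Bu4NF (THF) returns 12.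

Step 11 (the proposed new palladium 1,1-oxyalkenylation). Risks are release of the simple Heck dienoate 18 without re-addition, attack of the alcohol on 17 itself, and a modest trans:cis ratio. The fallback uses only known chemistry (lactone, alkynyl ketal reduction, alkyne carbonylation); it sets out from 16 and comes back at 21.
- Hydroboration–oxidation of 16 (9-BBN, THF; NaOH, H2O2) gives (2R)-2-[2-(Diox)ethyl]pentane-1,5-diol F7.
- TEMPO/PhI(OAc)2 (CH2Cl2) oxidises the unbranched CH2OH and then the lactol to (5S)-5-[2-(Diox)ethyl]oxan-2-one F8.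
- LiC≡CSiMe3 (THF, −78 °C) gives (5S)-5-[2-(Diox)ethyl]-2-[(trimethylsilyl)ethynyl]oxan-2-ol F9.
- Et3SiH/BF3·OEt2 (CH2Cl2–MeCN, −78 °C) delivers hydride axially to the oxocarbenium ion, placing the alkyne equatorial (2,5-trans), and gives trimethyl({(2R,5R)-5-[2-(Diox)ethyl]oxan-2-yl}ethynyl)silane F10.
- K2CO3/MeOH gives (2R,5R)-5-[2-(Diox)ethyl]-2-ethynyloxane F11.
- Branched-selective methoxycarbonylation (Pd(OAc)2, 2-(diphenylphosphino)pyridine, MeSO3H, CO, MeOH, 50 °C), in which the acidic methanol also removes the acetonide, gives methyl 2-{(2R,5S)-5-[(3R,4R,7E)-3,4-dihydroxy-4,8,12-trimethyltrideca-7,11-dien-1-yl]oxan-2-yl}prop-2-enoate F12.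
- LiOH (THF–H2O) then gives 21.

## Further compounds

F1 | step 4 | (3R)-3-[(4-methoxyphenyl)methoxy]oxolan-2-one | COc1ccc(CO[C@@H]2CCOC2=O)cc1
F2 | step 4 | (3R)-5-hydroxy-3-[(4-methoxyphenyl)methoxy]pentan-2-one | CC(=O)[C@H](OCc1ccc(OC)cc1)CCO
F3 | step 4 | (3R,4R,7E)-3-[(4-methoxyphenyl)methoxy]-4,8,12-trimethyltrideca-7,11-diene-1,4-diol | OCC[C@@H](OCc1ccc(OC)cc1)[C@](C)(O)CC/C=C(\C)CCC=C(C)C
F4 | step 7 | (5S)-5-({[tert-butyl(diphenyl)silyl]oxy}methyl)furan-2(5H)-one | O=C1C=C[C@@H](CO[Si](c2ccccc2)(c2ccccc2)C(C)(C)C)O1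
F5 | step 7 | [2-(Diox)ethyl]magnesium iodide | I[Mg]CC[C@H]1OC(C)(C)O[C@]1(C)CC/C=C(\C)CCC=C(C)C
F6 | step 7 | (4S,5S)-5-({[tert-butyl(diphenyl)silyl]oxy}methyl)-4-[2-(Diox)ethyl]oxolan-2-one | O=C1C[C@H](CC[C@H]2OC(C)(C)O[C@]2(C)CC/C=C(\C)CCC=C(C)C)[C@@H](CO[Si](c3ccccc3)(c3ccccc3)C(C)(C)C)O1
F7 | step 11 | (2R)-2-[2-(Diox)ethyl]pentane-1,5-diol | OCCC[C@@H](CO)CC[C@H]1OC(C)(C)O[C@]1(C)CC/C=C(\C)CCC=C(C)C
F8 | step 11 | (5S)-5-[2-(Diox)ethyl]oxan-2-one | O=C1CC[C@H](CC[C@H]2OC(C)(C)O[C@]2(C)CC/C=C(\C)CCC=C(C)C)CO1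
F9 | step 11 | (5S)-5-[2-(Diox)ethyl]-2-[(trimethylsilyl)ethynyl]oxan-2-ol | C[Si](C)(C)C#CC1(O)CC[C@H](CC[C@H]2OC(C)(C)O[C@]2(C)CC/C=C(\C)CCC=C(C)C)CO1
F10 | step 11 | trimethyl({(2R,5R)-5-[2-(Diox)ethyl]oxan-2-yl}ethynyl)silane | C[Si](C)(C)C#C[C@H]1CC[C@H](CC[C@H]2OC(C)(C)O[C@]2(C)CC/C=C(\C)CCC=C(C)C)CO1
F11 | step 11 | (2R,5R)-5-[2-(Diox)ethyl]-2-ethynyloxane | C#C[C@H]1CC[C@H](CC[C@H]2OC(C)(C)O[C@]2(C)CC/C=C(\C)CCC=C(C)C)CO1
F12 | step 11 | methyl 2-{(2R,5S)-5-[(3R,4R,7E)-3,4-dihydroxy-4,8,12-trimethyltrideca-7,11-dien-1-yl]oxan-2-yl}prop-2-enoate | C=C(C(=O)OC)[C@H]1CC[C@H](CC[C@@H](O)[C@](C)(O)CC/C=C(\C)CCC=C(C)C)CO1
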